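## Retrosynthetic overview
1. Cut the C(sp3)–C(sp2) bond between the chroman CH2CH2 arm and the E-trisubstituted alkene. This is a B-alkyl Suzuki–Miyaura coupling of a 2-vinylchroman with an (E)-alkenyl iodide that already carries the (Z)-enoate.
2. Cut O1–C2 and C3–C4 of the 2-vinylchroman together. This is a catalytic enantioselective inverse-demand hetero-Diels–Alder reaction of isoprene with the dearomatised ortho-quinone methide of the orcinol nucleus, and it sets C2.
3. The quinone methide comes from a benzylic alcohol, the alcohol from an aldehyde, and the aldehyde from orcinol. Formylation para to one OH tells the two hydroxyls apart.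
4. The alkenyl iodide comes from a Still–Gennari olefination (Z) and a Zr-catalysed methylalumination–iodination of pent-4-yn-1-ol (E).
5. Ring order: the benzene ring is bought as orcinol, and the dihydropyran is the only ring formed (step 3).

Assumption: the sense of induction in the new step 3 cannot be predicted, so a first screen fixes which catalyst antipode (from (R)- or (S)-BINOL) gives (S)-7; phosphonate 12 is taken as a catalogue reagent.

## Route

Step 1
Reactants: 1 orcinol (5-methylbenzene-1,3-diol)
Product: 3 2,4-dihydroxy-6-methylbenzaldehyde, via aryl iminium chloride 2 (not isolated)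
Conditions: POCl3 (1.5 equiv), DMF, 0 °C → rt; then ice–H2O
Reagents that add atoms: N,N-dimethylformamide, CN(C)C=O; water, O
Why: Vilsmeier–Haack formylation, in which the chloroiminium ion attacks the doubly activated C4 (para to one OH, ortho to the other) in preference to the position flanked by both hydroxyls, and water hydrolyses iminium 2 to the aldehyde.

Step 2
Reactants: 3 2,4-dihydroxy-6-methylbenzaldehyde
Product: 4 4-(hydroxymethyl)-5-methylbenzene-1,3-diol
Conditions: NaBH4 (0.6 equiv), THF–EtOH, 0 °C; pH 7 phosphate work-up, no chromatography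
Reagents that add atoms: none
Why: Borohydride 1,2-reduction of the aldehyde at 0 °C with limited hydride and a neutral work-up stops at the benzylic alcohol before quinone-methide-type over-reduction or self-condensation sets in.

Step 3
Reactants: 4 4-(hydroxymethyl)-5-methylbenzene-1,3-diol; 5 isoprene (2-methylbuta-1,3-diene)
Product: 7 (2S)-2-ethenyl-2,5-dimethyl-3,4-dihydro-2H-chromen-7-ol, via ortho-quinone methide 6 (not isolated)
Conditions: BINOL-derived IDPi Brønsted acid (5 mol %), isoprene (20 equiv), 5 Å MS, CH2Cl2, −40 °C, 4 added by syringe pump (Et2O solution, 12 h); Et3N quench at −40 °C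
Reagents that add atoms: none
Why: Proposed new method: the strong confined acid dehydrates the doubly O-activated benzylic alcohol to the dearomatised ortho-quinone methide 6, held as an H-bonded ion pair in the chiral pocket, and isoprene adds in an asynchronous inverse-electron-demand hetero-Diels–Alder reaction in which its C1 attacks the methide carbon (charge building at the tertiary allylic C2) and the carbonyl oxygen closes on C2 to restore the arene, with the catalyst wall blocking one face of 6 and placing the flat vinyl group endo and the methyl exo so that C2 forms as (S); the closest known reaction types are chiral N-triflylphosphoramide-catalysed [4+2] cycloadditions of in situ formed ortho-quinone methides with styrenes and other unactivated alkenes, and IDPi-catalysed hetero-Diels–Alder reactions of simple dienes.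

Step 4
Reactants: 8 pent-4-yn-1-ol
Product: 10 (4E)-5-iodo-4-methylpent-4-en-1-ol, via alkenylalane 9 (not isolated)
Conditions: AlMe3 (3 equiv), Cp2ZrCl2 (25 mol %), CH2Cl2, 0 °C → rt; then I2, THF, −30 °C; aq. K2CO3 work-up
Reagents that add atoms: trimethylaluminium, C[Al](C)C; iodine, II
Why: Negishi Zr-catalysed methylalumination adds Me and Al syn across the alkyne with Al at the terminus, and iodinolysis of alkenylalane 9 goes with retention to give the E-iodide.

Step 5
Reactants: 10 (4E)-5-iodo-4-methylpent-4-en-1-ol
Product: 11 (4E)-5-iodo-4-methylpent-4-enal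
Conditions: TEMPO (10 mol %), PhI(OAc)2 (1.1 equiv), CH2Cl2, rt
Reagents that add atoms: none
Why: TEMPO/PhI(OAc)2 (oxoammonium) oxidation of a primary alcohol stops at the aldehyde and leaves the alkenyl iodide untouched.

Step 6
Reactants: 11 (4E)-5-iodo-4-methylpent-4-enal; 12 methyl 2-[bis(2,2,2-trifluoroethoxy)phosphoryl]propanoate
Product: 14 methyl (2Z,6E)-7-iodo-2,6-dimethylhepta-2,6-dienoate, via potassium phosphonate carbanion 13 (not isolated)
Conditions: 12, KHMDS, 18-crown-6, THF, −78 °C; then 11
Reagents that add atoms: none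
Why: Still–Gennari variant of the Horner–Wadsworth–Emmons olefination, in which the electron-poor phosphonate and the dissociated K+/18-crown-6 counter-ion make elimination from the kinetic adduct fast and so give the Z-trisubstituted enoate.

Step 7
Reactants: 7 (2S)-2-ethenyl-2,5-dimethyl-3,4-dihydro-2H-chromen-7-ol; 14 methyl (2Z,6E)-7-iodo-2,6-dimethylhepta-2,6-dienoate
Product: 16 methyl (2Z,6E)-9-[(2R)-7-hydroxy-2,5-dimethyl-3,4-dihydro-2H-chromen-2-yl]-2,6-dimethylnona-2,6-dienoate, via bis-boryl chroman 15 (not isolated)
Conditions: 9-BBN (2.5 equiv), THF, rt → 40 °C; H2O (destroys excess borane); then 14, PdCl2(dppf) (5 mol %), AsPh3 (10 mol %), Cs2CO3, DMF–THF–H2O, rt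
Reagents that add atoms: none
Why: 9-BBN adds anti-Markovnikov to the only C=C of 7 (the phenol is merely O-borylated and is freed again by the aqueous base), and the B-alkyl Suzuki–Miyaura coupling joins the primary alkylborane to the alkenyl iodide with retention of the E geometry, leaving C2 (descriptor changes S → R by CIP priority only) and the Z-enoate untouched.

## Compound list
1 | orcinol (5-methylbenzene-1,3-diol) | Cc1cc(O)cc(O)c1 | starting material
2 | [(2,4-dihydroxy-6-methylphenyl)methylidene]dimethyliminium chloride | C[N+](C)=Cc1c(C)cc(O)cc1O.[Cl-] | intermediate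
3 | 2,4-dihydroxy-6-methylbenzaldehyde | O=Cc1c(C)cc(O)cc1O | intermediate
4 | 4-(hydroxymethyl)-5-methylbenzene-1,3-diol | OCc1c(C)cc(O)cc1O | intermediate
5 | isoprene (2-methylbuta-1,3-diene) | C=CC(C)=C | starting material
6 | 3-hydroxy-5-methyl-6-methylidenecyclohexa-2,4-dien-1-one | C=C1C(C)=CC(O)=CC1=O | intermediate
7 | (2S)-2-ethenyl-2,5-dimethyl-3,4-dihydro-2H-chromen-7-ol | C=C[C@]1(C)CCc2c(C)cc(O)cc2O1 | intermediate
8 | pent-4-yn-1-ol | C#CCCCO | starting material
9 | dimethylaluminium (4E)-5-(dimethylalumanyl)-4-methylpent-4-en-1-olate | C[Al](C)OCCC/C(C)=C/[Al](C)C | intermediate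
10 | (4E)-5-iodo-4-methylpent-4-en-1-ol | OCCC/C(C)=C/I | intermediate
11 | (4E)-5-iodo-4-methylpent-4-enal | O=CCC/C(C)=C/I | intermediate
12 | methyl 2-[bis(2,2,2-trifluoroethoxy)phosphoryl]propanoate | COC(=O)C(C)P(=O)(OCC(F)(F)F)OCC(F)(F)F | starting material
13 | potassium salt of the carbanion of 12 | [K+].COC(=O)[C-](C)P(=O)(OCC(F)(F)F)OCC(F)(F)F | intermediate
14 | methyl (2Z,6E)-7-iodo-2,6-dimethylhepta-2,6-dienoate | COC(=O)/C(C)=C\CC/C(C)=C/I | intermediate
15 | 9-{2-[(2R)-7-(9-borabicyclo[3.3.1]nonan-9-yloxy)-2,5-dimethyl-3,4-dihydro-2H-chromen-2-yl]ethyl}-9-borabicyclo[3.3.1]nonane | B1(C2CCCC1CCC2)CC[C@]3(C)CCc4c(C)cc(OB5C6CCCC5CCC6)cc4O3 | intermediate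
16 | methyl (2Z,6E)-9-[(2R)-7-hydroxy-2,5-dimethyl-3,4-dihydro-2H-chromen-2-yl]-2,6-dimethylnona-2,6-dienoate | COC(=O)/C(C)=C\CC/C(C)=C/CC[C@]1(C)CCc2c(C)cc(O)cc2O1 | target

## Step count and risks
Total step count: 7.
Longest linear sequence: 4 steps (1 → 3 → 4 → 7 → 16, and equally 8 → 10 → 11 → 14 → 16).

**Step 3.** The risks are Friedel–Crafts self-condensation of the electron-rich nucleus with 6, partial formation of the 2-isopropenyl regioisomer, low ee, and acid ionisation of the tertiary allylic ether. The fallback sets out from aldehyde 3 and comes back at 7.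
- Claisen–Schmidt condensation with acetone (aq. NaOH) gives (E)-4-(2,4-dihydroxy-6-methylphenyl)but-3-en-2-one F1.
- Hydrogenation (H2, Pd/C, EtOAc) gives 4-(2,4-dihydroxy-6-methylphenyl)butan-2-one F2.
- Wittig ethylidenation (EtPPh3Br, excess KOtBu, THF) gives 5-methyl-4-(3-methylpent-3-en-1-yl)benzene-1,3-diol F3 as an E/Z mixture.
- An enantioselective Wacker-type oxidative cyclisation (Pd(TFA)2, chiral BOXAX ligand, p-benzoquinone, MeOH) proceeds by oxypalladation at the tertiary carbon and β-hydride elimination from the methyl group, which gives 7.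

**Step 7.** The risks are slow transmetalation of the borane next to the quaternary centre, interference of the free phenol, and protodeboronation. The fallback sets out from 7, builds the E-alkene by sigmatropic rearrangement instead of cross-coupling, and comes back at 16.
- Linear-selective Rh-catalysed hydroformylation (Rh(acac)(CO)2, bisphosphite ligand, CO/H2) gives 3-[(2S)-7-hydroxy-2,5-dimethyl-3,4-dihydro-2H-chromen-2-yl]propanal F4.
- Isopropenylmagnesium bromide (2.2 equiv) gives (2S)-2-(3-hydroxy-4-methylpent-4-en-1-yl)-2,5-dimethyl-3,4-dihydro-2H-chromen-7-ol F5 as carbinol epimers.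
- Johnson–Claisen rearrangement (MeC(OMe)3, cat. EtCO2H, 140 °C) gives methyl (4E)-7-[(2R)-7-hydroxy-2,5-dimethyl-3,4-dihydro-2H-chromen-2-yl]-4-methylhept-4-enoate F6.
- DIBAL-H at −78 °C gives (4E)-7-[(2R)-7-hydroxy-2,5-dimethyl-3,4-dihydro-2H-chromen-2-yl]-4-methylhept-4-enal F7.
- Still–Gennari olefination with carbanion 13, using one extra equivalent of base for the phenol, gives 16.

**Step 2.** The risks are over-reduction to the methyl compound and oligomerisation of 4 on isolation. The fallback sets out from 3, reaches the quinone methide by oxidation instead of ionisation, and comes back at 6.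
- Deliberate exhaustive reduction (H2, Pd/C, AcOH) gives the robust 4,5-dimethylbenzene-1,3-diol F8.
- Only its C4 methyl group is ortho/para to the hydroxyls. Two-electron oxidation with Ag2O, in the presence of isoprene and the chiral acid, gives 6, which is trapped as in step 3.

## Further compounds
F1 | step 3 | (E)-4-(2,4-dihydroxy-6-methylphenyl)but-3-en-2-one | CC(=O)/C=C/c1c(C)cc(O)cc1O
F2 | step 3 | 4-(2,4-dihydroxy-6-methylphenyl)butan-2-one | CC(=O)CCc1c(C)cc(O)cc1O
F3 | step 3 | 5-methyl-4-(3-methylpent-3-en-1-yl)benzene-1,3-diol (E/Z mixture) | CC=C(C)CCc1c(C)cc(O)cc1O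
F4 | step 7 | 3-[(2S)-7-hydroxy-2,5-dimethyl-3,4-dihydro-2H-chromen-2-yl]propanal | O=CCC[C@]1(C)CCc2c(C)cc(O)cc2O1
F5 | step 7 | (2S)-2-(3-hydroxy-4-methylpent-4-en-1-yl)-2,5-dimethyl-3,4-dihydro-2H-chromen-7-ol (carbinol epimers) | C=C(C)C(O)CC[C@]1(C)CCc2c(C)cc(O)cc2O1
F6 | step 7 | methyl (4E)-7-[(2R)-7-hydroxy-2,5-dimethyl-3,4-dihydro-2H-chromen-2-yl]-4-methylhept-4-enoate | COC(=O)CC/C(C)=C/CC[C@]1(C)CCc2c(C)cc(O)cc2O1
F7 | step 7 | (4E)-7-[(2R)-7-hydroxy-2,5-dimethyl-3,4-dihydro-2H-chromen-2-yl]-4-methylhept-4-enal | O=CCC/C(C)=C/CC[C@]1(C)CCc2c(C)cc(O)cc2O1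
F8 | step 2 | 4,5-dimethylbenzene-1,3-diol | Cc1cc(O)cc(O)c1C
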